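**Plan**

- Locants (labdane style): ring B = C5–C6–C7–C8–C9–C10; lactone ring = O–C2(=O)–C1–C10–C9–C8; C4 = CMe2 carrying the C3 acid; side chain C11–C15; β is the face of the C20 methyl on C10.
- Enabling feature: the δ-lactone bridges C8 and C10 of ring B as a 2-oxabicyclo[3.3.1]nonan-3-one. Removing its ring oxygen leaves the cyclopentanone C2–C1–C10–C9–C8 of a bicyclo[3.2.1]octan-6-one, so C8–O is cut as a retro-Baeyer–Villiger step.
- Cuts, in order: C13–C14 (vinyl), C11–C12 (methallyl), C8–O (oxygen insertion), C9–C11 (methylenation), C2–C8 (bridged aldol), C10–C1 (allylation), C4–C5 (Mukaiyama–Michael), C5=C10 (metathesis), C9–C10 and C7–C8 (acyclic assembly).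
- Forward: ring B closes first by ring-closing metathesis and the cyclopentane ring second by aldol addition. That ring is then expanded to the lactone, and the side chain is added last in two C–C bond formations.
- Stereochemistry: C6 comes from resolved (S)-2-vinyloxirane and is relayed to C5 (anti addition), C10 (anti allylation), C8 (only the α face can be bridged) and C9 (hydroboration from the two-carbon-bridge side). C8–O forms with retention, C11 is set by a pinene-derived borane, and C13 by chelation to the C11 alkoxide.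

Key step: step 16

Remark: C8 is carried as a mixture of epimers in 5–17, because it is fixed only when the C2–C8 bond forms. The C2 carbinol of 18–23 is drawn as the expected exo epimer, although either epimer would serve because C2 is oxidised in step 15. TMSE = 2-(trimethylsilyl)ethyl.

Step 1
Reactants: 1 rac-2-vinyloxirane (butadiene monoxide)
Product: 2 (S)-2-vinyloxirane
Conditions: (S,S)-(salen)Co(OAc) (0.5–1 mol %; salen = N,N′-bis(3,5-di-tert-butylsalicylidene)cyclohexane-1,2-diamine dianion), H2O (0.6 equiv), THF, 0 °C → rt; distillation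
Reagents that add atoms: none
Why: Hydrolytic kinetic resolution, in which the chiral cobalt–salen acetate hydrolyses the (R)-epoxide much faster than the (S)-epoxide, so that distillation should leave 2, whose stereocentre becomes C6 and is the only source of absolute configuration for the ring system.

Step 2
Reactants: 2 (S)-2-vinyloxirane; 3 4-propanoylmorpholine
Product: 5 (4R)-4-hydroxy-2-methyl-1-(morpholin-4-yl)hex-5-en-1-one (C8 epimers), via lithium enolate 4 (not isolated)
Conditions: 3, LDA (LiN(i-Pr)2), LiCl, THF, −78 → 0 °C; then 2, 0 °C → rt; H2O quench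
Reagents that add atoms: LDA, CC(C)[N-]C(C)C.[Li+] (lithium of 4 only)
Why: Alkylation of an amide enolate with a terminal epoxide, an SN2 opening at the unsubstituted carbon (C7) that forms C7–C8 without touching the C6–O bond, so C6 is retained while the new C8 centre forms unselectively and is of no consequence.

Step 3
Reactants: 5 hydroxy amide
Product: 6 (4R)-4-(tert-butyldimethylsilyloxy)-2-methyl-1-(morpholin-4-yl)hex-5-en-1-one (C8 epimers)
Conditions: TBSCl, imidazole, DMF, rt
Reagents that add atoms: tert-butyldimethylsilyl chloride, CC(C)(C)[Si](C)(C)Cl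
Why: Standard silylation of a secondary allylic alcohol, giving the silyl ether that later marks the α face of ring B.

Step 4
Reactants: 6 silyloxy amide
Product: 7 (6R)-6-(tert-butyldimethylsilyloxy)-2,4-dimethylocta-1,7-dien-3-one (C8 epimers)
Conditions: isopropenylmagnesium bromide, THF, 0 °C → rt; inverse quench into cold aqueous citric acid
Reagents that add atoms: isopropenylmagnesium bromide, C=C(C)[Mg]Br
Why: Acylation of a Grignard reagent by a morpholine amide, which like a Weinreb amide holds the tetrahedral magnesium adduct until the quench and so stops at the ketone, the acidic inverse quench keeping liberated morpholine from adding to the new enone.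

Step 5
Reactants: 7 dienone
Product: 8 (4R)-4-(tert-butyldimethylsilyloxy)-2,6-dimethylcyclohex-2-en-1-one (ring B enone; C8 epimers)
Conditions: second-generation Grubbs catalyst (5 mol %), CH2Cl2, reflux
Reagents that add atoms: none
Why: Ring-closing metathesis of a 1,7-diene to the six-membered ring B (C5=C10), a closure well known for methacryloyl-type enones with ruthenium N-heterocyclic-carbene catalysts and one that leaves C6 untouched.

Step 6
Reactants: 9 isobutyryl chloride; 10 2-(trimethylsilyl)ethanol
Product: 11 2-(trimethylsilyl)ethyl 2-methylpropanoate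
Conditions: Et3N, DMAP (cat), CH2Cl2, 0 °C → rt
Reagents that add atoms: none
Why: Acylation of a primary alcohol by an acid chloride, chosen so that the C3 acid is masked as an ester that fluoride will remove together with the C6 silyl ether at the end.

Step 7
Reactants: 11 TMSE isobutyrate
Product: 13 2-methyl-1-(trimethylsilyloxy)-1-[2-(trimethylsilyl)ethoxy]prop-1-ene, via lithium enolate 12 (not isolated)
Conditions: LDA, THF, −78 °C; TMSCl, −78 °C → rt
Reagents that add atoms: LDA, CC(C)[N-]C(C)C.[Li+] (lithium of 12 only); chlorotrimethylsilane, C[Si](C)(C)Cl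
Why: O-Silylation of an ester lithium enolate, the standard preparation of ketene silyl acetals from isobutyrates, with no enolate-geometry issue because C4 carries two methyl groups.

Step 8
Reactants: 8 ring B enone; 13 ketene silyl acetal
Product: 14 TMSE 2-[(1S,6R)-6-(tert-butyldimethylsilyloxy)-2,4-dimethyl-3-(trimethylsilyloxy)cyclohex-2-en-1-yl]-2-methylpropanoate (C4 group 5β; OTBS 6α; C8 epimers)
Conditions: HNTf2 (2 mol %), CH2Cl2, −78 °C; Et3N quench
Reagents that add atoms: none
Why: Mukaiyama–Michael addition under silylium catalysis, in which the bulky ketene acetal attacks C5 anti to the C6 silyloxy group, as is usual for 4-silyloxycyclohexenones (setting 5β-C4 trans to 6α-O), and silyl transfer stores the C9/C10 enolate regiospecifically as its trimethylsilyl enol ether.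

Step 9
Reactants: 14 silyl enol ether
Product: 15 TMSE 2-[(1S,2R,6R)-2-allyl-6-(tert-butyldimethylsilyloxy)-2,4-dimethyl-3-oxocyclohexyl]-2-methylpropanoate (allyl 10α; C20 methyl 10β; C8 epimers)
Conditions: allyl methyl carbonate, Pd2(dba)3·CHCl3 (2.5 mol %), dppe (5 mol %), THF, reflux
Reagents that add atoms: allyl methyl carbonate, C=CCOC(=O)OC
Why: Tsuji allylation of a silyl enol ether under neutral conditions, in which methoxide set free when zerovalent palladium ionises the carbonate desilylates 14 and the regiodefined C10 enolate is allylated on the α face, opposite the C5 tert-alkyl group that A(1,2) strain with the C10 methyl forces pseudo-axial, which sets the quaternary centre C10 (C1 α, C20 β).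

Step 10
Reactants: 15 allyl ketone
Product: 17 keto aldehyde (C9 ketone; 10α-CH2CHO arm C1–C2; C8 epimers), via secondary ozonide 16 (not isolated)
Conditions: O3, CH2Cl2, −78 °C; Me2S, −78 °C → rt
Reagents that add atoms: ozone, [O-][O+]=O
Why: Ozonolysis with reductive work-up cleaves the only C=C bond of 15 and turns the allyl group into the C1–C2 acetaldehyde arm.

Step 11
Reactants: 17 keto aldehyde
Product: 18 bridged ketol, TMSE 2-[3-(tert-butyldimethylsilyloxy)-6-hydroxy-1,5-dimethyl-8-oxobicyclo[3.2.1]octan-2-yl]-2-methylpropanoate (C2–OH exo; C9 ketone; C17 methyl β)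
Conditions: K2CO3 (0.2 equiv), MeOH, 0 °C → rt
Reagents that add atoms: none
Why: Intramolecular aldol addition closing the five-membered ring C2–C1–C10–C9–C8 (the closure that also turns 1,4-dicarbonyl compounds into cyclopentenones), in which C8 is the only enolisable position of the ketone and the aldehyde arm hangs from the α face of C10, so the C2–C8 bond can form only on that face, fixing C8 with its methyl β, while dehydration is impossible because C8 becomes quaternary.

Step 12
Reactants: 18 bridged ketol
Product: 19 C2 triethylsilyl ether of 18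
Conditions: TESOTf, 2,6-lutidine, CH2Cl2, −78 → 0 °C
Reagents that add atoms: triethylsilyl triflate, CC[Si](CC)(CC)OS(=O)(=O)C(F)(F)F
Why: Silyl triflate silylation of a hindered secondary alcohol with a non-nucleophilic base, which blocks retro-aldol cleavage during the basic olefination that follows.

Step 13
Reactants: 19 silylated ketol
Product: 20 8-methylenebicyclo[3.2.1]octane (C9=C11H2; C2–OTES; 6α-OTBS; 5β-CMe2CO2TMSE)
Conditions: Ph3PCH3Br, KOt-Bu, toluene, 90 °C
Reagents that add atoms: methylenetriphenylphosphorane (from Ph3PCH3Br and KOt-Bu), C=P(c1ccccc1)(c1ccccc1)c1ccccc1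
Why: Wittig methylenation under the hot, alkoxide-generated ylide conditions used for fenchone-type ketones, where 19 cannot enolise and its β-oxygen is silylated, so neither epimerisation nor retro-aldol cleavage can compete with the slow addition to the strained bridge carbonyl.

Step 14
Reactants: 20 methylene compound
Product: 23 diol (C11–OH on 9β-CH2; C2–OH exo), via alkylborane 21 (not isolated), via TES-protected alcohol 22 (not isolated)
Conditions: BH3·THF, THF, 0 °C → rt; NaOH, H2O2, 0 °C; crude in AcOH–THF–H2O (3:1:1), rt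
Reagents that add atoms: borane (as BH3·THF), B (boron of 21 only); hydrogen peroxide, OO
Why: Hydroboration–oxidation places boron on the terminal carbon C11 and hydrogen on C9 from the face turned towards the two-carbon bridge C1–C2, because the opposite face is roofed by the C5–C6–C7 bridge and its C5 tert-alkyl group, so C11 ends up β and H9 α, and the aqueous acetic acid then removes only the triethylsilyl ether.

Step 15
Reactants: 23 diol
Product: 24 bridged ketone, TMSE 2-[3-(tert-butyldimethylsilyloxy)-8-(hydroxymethyl)-1,5-dimethyl-6-oxobicyclo[3.2.1]octan-2-yl]-2-methylpropanoate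
Conditions: aqueous NaOCl (1.1 equiv), AcOH, 0 °C → rt
Reagents that add atoms: none
Why: Stevens oxidation, in which hypochlorous acid in acetic acid oxidises secondary alcohols far faster than primary ones and the primary C11 alcohol is in addition neopentyl-like, so only C2 should be taken to the ketone.

Step 16
Reactants: 24 bridged ketone (bicyclo[3.2.1]octan-6-one)
Product: 26 bridged lactone, TMSE 2-[7-(tert-butyldimethylsilyloxy)-9-(hydroxymethyl)-1,5-dimethyl-3-oxo-2-oxabicyclo[3.3.1]nonan-6-yl]-2-methylpropanoate, via Criegee adduct 25 (not isolated)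
Conditions: mCPBA (2–3 equiv), CH2Cl2, 0 °C → rt
Reagents that add atoms: 3-chloroperbenzoic acid, O=C(OO)c1cccc(Cl)c1
Why: The peracid adds to the C2 carbonyl from the open exo face (the side of H9) to give Criegee adduct 25, and loss of 3-chlorobenzoate is concerted with the 1,2-shift of the C2–C8 bond to the proximal peroxide oxygen. This is a Baeyer–Villiger oxidation of a bridged cyclopentanone, its closest analogues being bicyclo[3.2.1]octan-6-ones and camphor-type ketones that give bridged lactones by bridgehead migration. No ring is closed by cyclisation: the five-membered ring C2–C1–C10–C9–C8 is enlarged by oxygen insertion to the six-membered ring O–C2–C1–C10–C9–C8, which turns the bicyclo[3.2.1]octanone into the 2-oxabicyclo[3.3.1]nonan-3-one. The C8–O stereocentre is controlled by the suprafacial nature of the shift, so C8 keeps the configuration fixed in step 11 and the oxygen takes the α position formerly held by C2, cis to C1 as the bicycle demands. The step needs regioselectivity (C8 rather than C1 migration), secured by a fully substituted, cation-stabilising carbon competing against a primary methylene, and chemoselectivity, secured because 24 has no alkene, its ester and silyl ether are inert and a primary alcohol is not attacked by the peracid.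

Step 17
Reactants: 26 bridged lactone
Product: 27 C11 aldehyde (9β-CHO lactone)
Conditions: Dess–Martin periodinane, CH2Cl2, 0 °C → rt; used crude
Reagents that add atoms: none
Why: Dess–Martin oxidation of a hindered primary alcohol under essentially neutral conditions, chosen because 27 is a β-acyloxy aldehyde that a base could cleave by elimination across C8–C9 or epimerise at C9.

Step 18
Reactants: 27 C11 aldehyde
Product: 29 (11S)-homoallylic alcohol (C11–OH; C12H2–C13(CH3)=CH2), via borinate ester 28 (not isolated)
Conditions: (−)-Ipc2BOMe, methallylmagnesium chloride, Et2O, −78 °C → rt; then 27, Et2O, −78 °C; 30% H2O2, pH 7 phosphate buffer, MeOH, 0 °C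
Reagents that add atoms: B-methallyldiisopinocampheylborane of the (+)-α-pinene series (made in the flask), C=C(C)CB([C@@H]1C[C@@H]2C[C@H]([C@H]1C)C2(C)C)[C@@H]1C[C@@H]2C[C@H]([C@H]1C)C2(C)C
Why: Brown asymmetric methallylboration through a chair transition state, in which the reagent of the (+)-α-pinene series attacks the Si face of the aldehyde and should set 11S, the substrate bias being small because both flanks of C9 (C8 and C10) are quaternary and methyl-bearing, while the neutral low-temperature conditions spare the β-acyloxy aldehyde.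

Step 19
Reactants: 29 homoallylic alcohol
Product: 31 (11S)-β-hydroxy methyl ketone (C13 ketone), via secondary ozonide 30 (not isolated)
Conditions: O3, CH2Cl2, −78 °C; Me2S, −78 °C → rt
Reagents that add atoms: ozone, [O-][O+]=O
Why: Ozonolysis of the 1,1-disubstituted alkene, the only C=C bond present, unmasks the C13 methyl ketone without affecting C11.

Step 20
Reactants: 31 β-hydroxy ketone
Product: 33 (11S,13S)-diol (6-O-TBS ether; C3 TMSE ester of the target), via magnesium alkoxide 32 (not isolated)
Conditions: vinylmagnesium bromide (3.5 equiv), CH2Cl2–THF, −78 °C; H2O quench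
Reagents that add atoms: vinylmagnesium bromide, C=C[Mg]Br
Why: Chelation-controlled Grignard addition to a β-hydroxy ketone, in which the first equivalent forms magnesium alkoxide 32, whose six-membered chelate with the C13 carbonyl places the bulky C9 residue equatorial, and axial attack of the next equivalent (the sense that gives syn-1,3-diols in chelate-controlled reductions) should set 13S, while the ketone outruns the hindered lactone and ester at low temperature.

Step 21
Reactants: 33 protected diol
Product: 34 target CNP0297019.2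
Conditions: TBAF (excess), THF, rt → 40 °C; work-up at pH 4
Reagents that add atoms: none
Why: Fluoride-induced desilylation, in which attack at silicon fragments the TMSE ester to ethene and the C3 carboxylate and cleaves the C6 silyl ether in the same operation, under conditions that should leave the lactone, the tertiary allylic alcohol and all stereocentres untouched.

**Compound list**

1 | rac-2-vinyloxirane (butadiene monoxide) | C=CC1CO1 | starting material
2 | (S)-2-vinyloxirane | C=C[C@H]1CO1 | intermediate
3 | 4-propanoylmorpholine | CCC(=O)N1CCOCC1 | starting material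
4 | lithium (Z)-enolate of 3 | C/C=C(\[O-])N1CCOCC1.[Li+] | intermediate
5 | (4R)-4-hydroxy-2-methyl-1-(morpholin-4-yl)hex-5-en-1-one (C8 epimers) | O=C(N1CCOCC1)C(C)C[C@@H](O)C=C | intermediate
6 | (4R)-4-(tert-butyldimethylsilyloxy)-2-methyl-1-(morpholin-4-yl)hex-5-en-1-one (C8 epimers) | O=C(N1CCOCC1)C(C)C[C@@H](O[Si](C)(C)C(C)(C)C)C=C | intermediate
7 | (6R)-6-(tert-butyldimethylsilyloxy)-2,4-dimethylocta-1,7-dien-3-one (C8 epimers) | C=C(C)C(=O)C(C)C[C@@H](O[Si](C)(C)C(C)(C)C)C=C | intermediate
8 | (4R)-4-(tert-butyldimethylsilyloxy)-2,6-dimethylcyclohex-2-en-1-one (C8 epimers) | CC1C[C@@H](O[Si](C)(C)C(C)(C)C)C=C(C)C1=O | intermediate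
9 | isobutyryl chloride | CC(C)C(=O)Cl | starting material
10 | 2-(trimethylsilyl)ethanol | OCC[Si](C)(C)C | starting material
11 | 2-(trimethylsilyl)ethyl 2-methylpropanoate | CC(C)C(=O)OCC[Si](C)(C)C | intermediate
12 | lithium enolate of 11 | CC(C)=C([O-])OCC[Si](C)(C)C.[Li+] | intermediate
13 | 2-methyl-1-(trimethylsilyloxy)-1-[2-(trimethylsilyl)ethoxy]prop-1-ene | CC(C)=C(O[Si](C)(C)C)OCC[Si](C)(C)C | intermediate
14 | Michael adduct as C9 trimethylsilyl enol ether (5β-CMe2CO2TMSE, 6α-OTBS, C8 epimers) | CC1C[C@@H](O[Si](C)(C)C(C)(C)C)[C@H](C(C)(C)C(=O)OCC[Si](C)(C)C)C(C)=C1O[Si](C)(C)C | intermediate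
15 | 10α-allyl-10β-methyl ketone (C8 epimers) | C=CC[C@@]1(C)C(=O)C(C)C[C@@H](O[Si](C)(C)C(C)(C)C)[C@@H]1C(C)(C)C(=O)OCC[Si](C)(C)C | intermediate
16 | secondary ozonide of 15 | C1OOC(O1)C[C@@]2(C)C(=O)C(C)C[C@@H](O[Si](C)(C)C(C)(C)C)[C@@H]2C(C)(C)C(=O)OCC[Si](C)(C)C | intermediate
17 | keto aldehyde (C9 ketone, C2 aldehyde, C8 epimers) | O=CC[C@@]1(C)C(=O)C(C)C[C@@H](O[Si](C)(C)C(C)(C)C)[C@@H]1C(C)(C)C(=O)OCC[Si](C)(C)C | intermediate
18 | bridged ketol (6-hydroxybicyclo[3.2.1]octan-8-one, C2–OH exo) | O=C1[C@]2(C)C[C@H](O)[C@@]1(C)C[C@@H](O[Si](C)(C)C(C)(C)C)[C@@H]2C(C)(C)C(=O)OCC[Si](C)(C)C | intermediate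
19 | C2 triethylsilyl ether of 18 | O=C1[C@]2(C)C[C@H](O[Si](CC)(CC)CC)[C@@]1(C)C[C@@H](O[Si](C)(C)C(C)(C)C)[C@@H]2C(C)(C)C(=O)OCC[Si](C)(C)C | intermediate
20 | C9 exocyclic methylene compound | C=C1[C@]2(C)C[C@H](O[Si](CC)(CC)CC)[C@@]1(C)C[C@@H](O[Si](C)(C)C(C)(C)C)[C@@H]2C(C)(C)C(=O)OCC[Si](C)(C)C | intermediate
21 | C11 alkylborane (9β-CH2BH2) | BC[C@H]1[C@]2(C)C[C@H](O[Si](CC)(CC)CC)[C@@]1(C)C[C@@H](O[Si](C)(C)C(C)(C)C)[C@@H]2C(C)(C)C(=O)OCC[Si](C)(C)C | intermediate
22 | C11 alcohol with C2–OTES | OC[C@H]1[C@]2(C)C[C@H](O[Si](CC)(CC)CC)[C@@]1(C)C[C@@H](O[Si](C)(C)C(C)(C)C)[C@@H]2C(C)(C)C(=O)OCC[Si](C)(C)C | intermediate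
23 | C2,C11 diol | OC[C@H]1[C@]2(C)C[C@H](O)[C@@]1(C)C[C@@H](O[Si](C)(C)C(C)(C)C)[C@@H]2C(C)(C)C(=O)OCC[Si](C)(C)C | intermediate
24 | bridged ketone (bicyclo[3.2.1]octan-6-one, 9β-CH2OH) | OC[C@H]1[C@]2(C)CC(=O)[C@@]1(C)C[C@@H](O[Si](C)(C)C(C)(C)C)[C@@H]2C(C)(C)C(=O)OCC[Si](C)(C)C | intermediate
25 | Criegee adduct (exo perester, endo OH at C2) | OC[C@H]1[C@]2(C)C[C@](O)(OOC(=O)c3cccc(Cl)c3)[C@@]1(C)C[C@@H](O[Si](C)(C)C(C)(C)C)[C@@H]2C(C)(C)C(=O)OCC[Si](C)(C)C | intermediate
26 | bridged lactone (2-oxabicyclo[3.3.1]nonan-3-one, 9β-CH2OH) | OC[C@H]1[C@]2(C)CC(=O)O[C@@]1(C)C[C@@H](O[Si](C)(C)C(C)(C)C)[C@@H]2C(C)(C)C(=O)OCC[Si](C)(C)C | intermediate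
27 | C11 aldehyde | O=C[C@H]1[C@]2(C)CC(=O)O[C@@]1(C)C[C@@H](O[Si](C)(C)C(C)(C)C)[C@@H]2C(C)(C)C(=O)OCC[Si](C)(C)C | intermediate
28 | diisopinocampheylborinate of 29 | C=C(C)C[C@H](OB([C@@H]3C[C@@H]4C[C@H]([C@H]3C)C4(C)C)[C@@H]3C[C@@H]4C[C@H]([C@H]3C)C4(C)C)[C@H]1[C@]2(C)CC(=O)O[C@@]1(C)C[C@@H](O[Si](C)(C)C(C)(C)C)[C@@H]2C(C)(C)C(=O)OCC[Si](C)(C)C | intermediate
29 | (11S)-homoallylic alcohol | C=C(C)C[C@H](O)[C@H]1[C@]2(C)CC(=O)O[C@@]1(C)C[C@@H](O[Si](C)(C)C(C)(C)C)[C@@H]2C(C)(C)C(=O)OCC[Si](C)(C)C | intermediate
30 | secondary ozonide of 29 | CC1(OCOO1)C[C@H](O)[C@H]2[C@]3(C)CC(=O)O[C@@]2(C)C[C@@H](O[Si](C)(C)C(C)(C)C)[C@@H]3C(C)(C)C(=O)OCC[Si](C)(C)C | intermediate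
31 | (11S)-β-hydroxy methyl ketone | CC(=O)C[C@H](O)[C@H]1[C@]2(C)CC(=O)O[C@@]1(C)C[C@@H](O[Si](C)(C)C(C)(C)C)[C@@H]2C(C)(C)C(=O)OCC[Si](C)(C)C | intermediate
32 | bromomagnesium C11 alkoxide of 31 | CC(=O)C[C@H](O[Mg]Br)[C@H]1[C@]2(C)CC(=O)O[C@@]1(C)C[C@@H](O[Si](C)(C)C(C)(C)C)[C@@H]2C(C)(C)C(=O)OCC[Si](C)(C)C | intermediate
33 | 6-O-TBS ether, C3 TMSE ester of the target | C=C[C@@](C)(O)C[C@H](O)[C@H]1[C@]2(C)CC(=O)O[C@@]1(C)C[C@@H](O[Si](C)(C)C(C)(C)C)[C@@H]2C(C)(C)C(=O)OCC[Si](C)(C)C | intermediate
34 | CNP0297019.2 | C=C[C@@](C)(O)C[C@H](O)[C@H]1[C@]2(C)CC(=O)O[C@@]1(C)C[C@@H](O)[C@@H]2C(C)(C)C(=O)O | target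

**Step count**

Total step count: 21. Longest linear sequence: 19 (steps 1–5 and 8–21).

**Steps most likely to fail**

Step 11. The bridged aldol addition is reversible. The strained ketol may not be favoured at equilibrium, or it may revert on handling.
- The fallback sets out from 15. LDA and TMSCl give the C8=C9 trimethylsilyl enol ether F1.
- N-Bromosuccinimide converts it into the C8 α-bromo ketone F2.
- Ozonolysis (O3, then Me2S) of the allyl group gives the bromo keto aldehyde F3.
- SmI2 in THF at −78 °C reduces the C8–Br bond to a samarium enolate that adds to the C2 aldehyde in an intramolecular Reformatsky-type reductive aldol.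
- The chelated aldolate of trivalent samarium should not revert at this temperature, and protonation brings the route back at 18.

Step 13. Addition of the bulky ylide to a carbonyl flanked by two quaternary bridgeheads may stall.
- The fallback sets out from 19 and replaces olefination and hydroboration by a one-carbon epoxide homologation.
- Dimethylsulfonium methylide (Corey–Chaykovsky reaction, Me3SI, NaH, DMSO–THF) should attack from the two-carbon-bridge side to give the spiro-epoxide F4, with oxygen on the β face.
- Methylaluminium bis(4-bromo-2,6-di-tert-butylphenoxide) in CH2Cl2 at −78 °C induces a Meinwald rearrangement. Hydride migrates to C9 anti to the departing oxygen and gives the 9β-carbaldehyde F5.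
- NaBH4 in MeOH reduces F5 to 22, where the route is rejoined before the acetic acid desilylation of step 14.

Step 18. Facial selectivity may be poor if the intrinsic bias of the aldehyde opposes the reagent. Slow addition would also leave time for elimination of the lactone carboxylate.
- The fallback sets out from 27 and fixes C11 by hydride delivery instead of carbon delivery.
- Uncatalysed addition of methallylboronic acid pinacol ester (toluene, rt) gives the carbinol under substrate control, expected in that case mainly as the 11R epimer F6.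
- Dess–Martin oxidation gives the C11 ketone F7.
- Luche-type reduction (NaBH4, CeCl3·7H2O, MeOH, −78 °C) lets the same Felkin-type bias guide hydride to the face that carbon had preferred. This inverts the outcome at C11 and returns the route at 29.

**Further compounds**

F1 | step 11 | C8=C9 trimethylsilyl enol ether of 15 | C=CC[C@@]1(C)C(O[Si](C)(C)C)=C(C)C[C@@H](O[Si](C)(C)C(C)(C)C)[C@@H]1C(C)(C)C(=O)OCC[Si](C)(C)C
F2 | step 11 | C8 α-bromo ketone (C8 epimers) | C=CC[C@@]1(C)C(=O)C(C)(Br)C[C@@H](O[Si](C)(C)C(C)(C)C)[C@@H]1C(C)(C)C(=O)OCC[Si](C)(C)C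
F3 | step 11 | bromo keto aldehyde (C8 epimers) | O=CC[C@@]1(C)C(=O)C(C)(Br)C[C@@H](O[Si](C)(C)C(C)(C)C)[C@@H]1C(C)(C)C(=O)OCC[Si](C)(C)C
F4 | step 13 | C9 spiro-epoxide (oxygen β, CH2 α) | C1O[C@]12[C@]3(C)C[C@H](O[Si](CC)(CC)CC)[C@@]2(C)C[C@@H](O[Si](C)(C)C(C)(C)C)[C@@H]3C(C)(C)C(=O)OCC[Si](C)(C)C
F5 | step 13 | 9β-carbaldehyde with C2–OTES | O=C[C@H]1[C@]2(C)C[C@H](O[Si](CC)(CC)CC)[C@@]1(C)C[C@@H](O[Si](C)(C)C(C)(C)C)[C@@H]2C(C)(C)C(=O)OCC[Si](C)(C)C
F6 | step 18 | (11R)-homoallylic alcohol (C11 epimer of 29) | C=C(C)C[C@@H](O)[C@H]1[C@]2(C)CC(=O)O[C@@]1(C)C[C@@H](O[Si](C)(C)C(C)(C)C)[C@@H]2C(C)(C)C(=O)OCC[Si](C)(C)C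
F7 | step 18 | C11 ketone (β,γ-unsaturated) | C=C(C)CC(=O)[C@H]1[C@]2(C)CC(=O)O[C@@]1(C)C[C@@H](O[Si](C)(C)C(C)(C)C)[C@@H]2C(C)(C)C(=O)OCC[Si](C)(C)C
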